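## Retrosynthetic overview

1. Target 29 ⇐ macrolactam 27 by carbamoylation of the C-7 hydroxyl and one basic methanolysis that removes two benzoates and two aryl silyl ethers.
2. The 19-membered ansa lactam is the only ring formed (step 15; the arene is bought) ⇐ intramolecular copper-catalysed N-arylation of bromo-dienamide 26.
3. C-4=C-5 (Z) ⇐ Z-selective cross-metathesis of vinyl carbinol 21 with dienamide 25 (proposed new step).
4. C-6/C-7, C-10/C-11 and C-14/C-15 ⇐ three chiral-phosphoric-acid-catalysed (Z)-allylborations of aldehydes 15, 10 and 4; C-12 ⇐ enamine-catalysed α-benzoyloxylation of aldehyde 9; the chain grows between them by hydroformylation and methacrolein cross-metathesis.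
5. Aryl core ⇐ achiral 3-bromo-2-hydroxy-5-methoxybenzaldehyde 1.

Conventions: C-1 to C-15 are the ansa-chain carbons (C-1 amide carbonyl, C-15 benzylic carbon); Ar = 3-bromo-2,5-bis(tert-butyldimethylsilyloxy)phenyl; TRIP = 3,3'-bis(2,4,6-triisopropylphenyl)-1,1'-binaphthyl-2,2'-diyl hydrogen phosphate.

Assumption: the sense of induction is taken from simple aldehydes ((R)-TRIP gives Re-face allyl transfer; (S)-2-tritylpyrrolidine gives the 2S acyloxy aldehyde); if a sense proves opposite, the antipodal catalyst is used. Compounds 1, 5, 14, 16, 22 and 23 are taken as commercial and are achiral.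

## Route

Step 1
Reactants: 1 3-bromo-2-hydroxy-5-methoxybenzaldehyde
Product: 3 3-bromo-2,5-dihydroxybenzaldehyde, via bis(dibromoboryl) aryl ether 2 (not isolated)
Conditions: BBr3 (3 equiv), CH2Cl2, −78 °C → rt; H2O, 0 °C
Reagents that add atoms: none
Why: BBr3 O-demethylation (Lewis-acid ether cleavage) is routine beside an aryl aldehyde and bromide and frees the bromohydroquinone so that both phenols can carry the same protecting group.

Step 2
Reactants: 3 3-bromo-2,5-dihydroxybenzaldehyde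
Product: 4 3-bromo-2,5-bis(tert-butyldimethylsilyloxy)benzaldehyde
Conditions: TBSCl (2.5 equiv), imidazole (5 equiv), DMAP (5 mol%), DMF, rt → 40 °C
Reagents that add atoms: tert-butyldimethylsilyl chloride, CC(C)(C)[Si](C)(C)Cl
Why: Standard phenol silylation gives aryl silyl ethers that tolerate the neutral and weakly acidic steps ahead and fall off in the final methanolysis.

Step 3
Reactants: 4 3-bromo-2,5-bis(tert-butyldimethylsilyloxy)benzaldehyde; 5 (Z)-crotylboronic acid pinacol ester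
Product: 7 (1R,2S)-1-Ar-2-methylbut-3-en-1-ol, via pinacol borate ester 6 (not isolated)
Conditions: (R)-TRIP (5 mol%), 5 (1.3 equiv), 4 Å MS, toluene, −30 °C; aq. NaHCO3 work-up
Reagents that add atoms: none
Why: Chiral-phosphoric-acid-catalysed crotylboration through a closed chair transition state sets the first stereocentres from achiral partners, the acid directing Re-face attack (C-15 R) and the Z-crotyl geometry giving the syn C-14 methyl (S).

Step 4
Reactants: 7 (1R,2S)-1-Ar-2-methylbut-3-en-1-ol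
Product: 8 1-bromo-2,5-bis(tert-butyldimethylsilyloxy)-3-[(1R,2S)-1-methoxy-2-methylbut-3-en-1-yl]benzene
Conditions: Me3OBF4 (3 equiv), 1,8-bis(dimethylamino)naphthalene (3 equiv), 4 Å MS, CH2Cl2, rt
Reagents that add atoms: trimethyloxonium tetrafluoroborate, C[O+](C)C.F[B-](F)(F)F
Why: O-Methylation with a Meerwein salt under non-basic conditions installs the C-15 methyl ether without the aryl-to-alkyl silyl migration that an alkoxide would trigger.

Step 5
Reactants: 8 1-bromo-2,5-bis(tert-butyldimethylsilyloxy)-3-[(1R,2S)-1-methoxy-2-methylbut-3-en-1-yl]benzene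
Product: 9 (4S,5R)-5-Ar-5-methoxy-4-methylpentanal
Conditions: Rh(acac)(CO)2 (1 mol%), Xantphos (3 mol%), CO/H2 (1:1, 10 bar), toluene, 70 °C
Reagents that add atoms: carbon monoxide, [C-]#[O+]
Why: Linear-selective hydroformylation with a wide-bite-angle diphosphine adds C-11 to the terminal alkene carbon, the allylic methyl branch reinforcing linear selectivity while aryl bromide and silyl ethers stay inert.

Step 6
Reactants: 9 (4S,5R)-5-Ar-5-methoxy-4-methylpentanal
Product: 10 (2S,4S,5R)-5-Ar-5-methoxy-4-methyl-1-oxopentan-2-yl benzoate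
Conditions: (S)-2-(triphenylmethyl)pyrrolidine (10 mol%), dibenzoyl peroxide (1.2 equiv), benzene-1,4-diol (10 mol%), THF, 0 °C; short silica pad, used at once
Reagents that add atoms: dibenzoyl peroxide, O=C(OOC(=O)c1ccccc1)c1ccccc1
Why: Enamine-catalysed α-benzoyloxylation sets C-12 (S) because the trityl group shields one face of the E-enamine and the peroxide oxygen is delivered to the other.

Step 7
Reactants: 10 (2S,4S,5R)-5-Ar-5-methoxy-4-methyl-1-oxopentan-2-yl benzoate; 5 (Z)-crotylboronic acid pinacol ester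
Product: 12 (3S,4R,5S,7S,8R)-8-Ar-4-hydroxy-8-methoxy-3,7-dimethyloct-1-en-5-yl benzoate, via pinacol borate ester 11 (not isolated)
Conditions: (R)-TRIP (5 mol%), 5 (1.5 equiv), 4 Å MS, toluene, −30 °C; aq. NaHCO3 work-up
Reagents that add atoms: none
Why: Second chiral-phosphoric-acid-catalysed crotylboration in which the catalyst's Re-face preference and the polar Felkin preference of the α-acyloxy aldehyde are matched (C-11 R, anti to the C-12 oxygen) and the Z-crotyl geometry gives the syn C-10 methyl (S).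

Step 8
Reactants: 12 (3S,4R,5S,7S,8R)-8-Ar-4-hydroxy-8-methoxy-3,7-dimethyloct-1-en-5-yl benzoate
Product: 13 (3S,4R,5S,7S,8R)-8-Ar-8-methoxy-3,7-dimethyloct-1-ene-4,5-diyl dibenzoate
Conditions: BzCl (2 equiv), pyridine, DMAP (10 mol%), CH2Cl2, 0 °C → rt
Reagents that add atoms: benzoyl chloride, O=C(Cl)c1ccccc1
Why: Acylation makes both C-11 and C-12 oxygens benzoates, so any 1,2-benzoyl migration is harmless and one methanolysis frees both at the end.

Step 9
Reactants: 13 (3S,4R,5S,7S,8R)-8-Ar-8-methoxy-3,7-dimethyloct-1-ene-4,5-diyl dibenzoate; 14 methacrolein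
Product: 15 (2E,4S,5R,6S,8S,9R)-9-Ar-9-methoxy-2,4,8-trimethyl-1-oxonon-2-ene-5,6-diyl dibenzoate
Conditions: 14 (10 equiv), second-generation Hoveyda–Grubbs catalyst RuCl2(H2IMes)(=CH-C6H4-2-OiPr) (7 mol%, two portions), CH2Cl2, 40 °C
Reagents that add atoms: none
Why: Olefin cross-metathesis with a 1,1-disubstituted enal gives the (E)-trisubstituted C-8=C-9 enal under thermodynamic control in one step and avoids a β-acyloxy aldehyde.

Step 10
Reactants: 16 allyl methyl ether
Product: 19 2-[(2Z)-3-methoxyprop-2-en-1-yl]-4,4,5,5-tetramethyl-1,3,2-dioxaborolane, via (Z)-3-methoxyallyllithium 17 (not isolated), via lithium isopropoxyborate complex 18 (not isolated)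
Conditions: s-BuLi (1.0 equiv), THF, −78 °C; 2-isopropoxy-4,4,5,5-tetramethyl-1,3,2-dioxaborolane (1.1 equiv), −78 °C → rt; HCl (1.0 equiv, Et2O); distillation
Reagents that add atoms: 2-isopropoxy-4,4,5,5-tetramethyl-1,3,2-dioxaborolane, CC(C)OB1OC(C)(C)C(C)(C)O1
Why: Allyl ether metalation gives the oxygen-chelated (Z)-alkoxyallyllithium, which is borylated at the γ-terminus with retention of the Z geometry (metalation–borylation).

Step 11
Reactants: 15 (2E,4S,5R,6S,8S,9R)-9-Ar-9-methoxy-2,4,8-trimethyl-1-oxonon-2-ene-5,6-diyl dibenzoate; 19 2-[(2Z)-3-methoxyprop-2-en-1-yl]-4,4,5,5-tetramethyl-1,3,2-dioxaborolane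
Product: 21 (3S,4S,5E,7S,8R,9S,11S,12R)-12-Ar-4-hydroxy-3,12-dimethoxy-5,7,11-trimethyldodeca-1,5-diene-8,9-diyl dibenzoate, via pinacol borate ester 20 (not isolated)
Conditions: (R)-TRIP (5 mol%), 19 (1.5 equiv), 4 Å MS, toluene, −40 °C; aq. NaHCO3 work-up
Reagents that add atoms: none
Why: Chiral-phosphoric-acid-catalysed γ-alkoxyallylboration of the enal through the same closed transition state gives C-7 (S) by Re-face attack and the syn C-6 methoxy group (S) from the Z-enol ether, the remote centres being too far away to interfere.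

Step 12
Reactants: 22 acrolein; 23 ethyl 2-(triphenylphosphoranylidene)propanoate
Product: 24 ethyl (2E)-2-methylpenta-2,4-dienoate
Conditions: 22 (1.5 equiv), CH2Cl2, 0 °C → rt
Reagents that add atoms: none
Why: Wittig olefination with a stabilised α-methyl ylide adds 1,2 to acrolein and gives the (E)-trisubstituted dienoate.

Step 13
Reactants: 24 ethyl (2E)-2-methylpenta-2,4-dienoate
Product: 25 (2E)-2-methylpenta-2,4-dienamide
Conditions: AlMe3 (3 equiv), NH4Cl (3 equiv), toluene, 0 °C → rt; then 24, 50 °C; 1 M HCl work-up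
Reagents that add atoms: ammonium chloride, [NH4+].[Cl-]
Why: Aluminium-amide aminolysis of the ester gives the primary amide without conjugate addition to the diene.

Step 14
Reactants: 21 (3S,4S,5E,7S,8R,9S,11S,12R)-12-Ar-4-hydroxy-3,12-dimethoxy-5,7,11-trimethyldodeca-1,5-diene-8,9-diyl dibenzoate; 25 (2E)-2-methylpenta-2,4-dienamide
Product: 26 (2E,4Z,6S,7S,8E,10S,11R,12S,14S,15R)-15-Ar-11,12-bis(benzoyloxy)-7-hydroxy-6,15-dimethoxy-2,8,10,14-tetramethylpentadeca-2,4,8-trienamide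
Conditions: 25 (3 equiv), Ru(κ2-NO3)(κ2-C,C-L)(=CH-C6H4-2-OiPr) (10 mol%; L = 1-(adamantan-1-yl)-3-(2,6-diisopropylphenyl)imidazolidin-2-ylidene metalated at an adamantyl CH), BHT (5 mol%), THF, 35 °C, static vacuum
Reagents that add atoms: none
Why: Proposed new method: Z-selective cross-metathesis of an α-alkoxy-branched terminal alkene with the terminal vinyl group of an electron-poor (2E)-2,4-dienamide, in which the side-bound ruthenacyclobutane of the cyclometalated catalyst forces both substituents away from the N-aryl group so that C-4=C-5 forms syn (Z), while the trisubstituted C-2=C-3 and C-8=C-9 bonds are too hindered to enter the cycle and the (E)-disposed carbonyl cannot chelate the carbene; the closest known reaction type is Z-selective cross-metathesis of simple terminal alkenes with alkyl-substituted (3E)-1,3-dienes and of allylic-substituted alkenes with this catalyst class, and neither a dienamide partner nor this pairing has been described.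

Step 15
Reactants: 26 (2E,4Z,6S,7S,8E,10S,11R,12S,14S,15R)-15-Ar-11,12-bis(benzoyloxy)-7-hydroxy-6,15-dimethoxy-2,8,10,14-tetramethylpentadeca-2,4,8-trienamide
Product: 27 19-membered macrolactam (6S,7S,10S,11R,12S,14S,15R; 2E,4Z,8E) bearing free 7-OH and 11,12-dibenzoate and two aryl tert-butyldimethylsilyl ethers
Conditions: CuI (0.5 equiv), N,N'-dimethylethylenediamine (1.0 equiv), K2CO3 (2.5 equiv), toluene (2 mM), 100 °C
Reagents that add atoms: none
Why: Intramolecular copper-catalysed amidation (Goldberg-type N-arylation) of the aryl bromide by the primary dienamide closes the ansa ring, a ring closure precedented for ansamycin lactams, and the weak base in toluene spares benzoates, silyl ethers and the free secondary alcohol.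

Step 16
Reactants: 27 19-membered macrolactam bearing free 7-OH
Product: 29 target ansamycin hydroquinone CNP0523404.1, via N-trichloroacetyl carbamate 28 (not isolated)
Conditions: Cl3CC(O)NCO (1.5 equiv), CH2Cl2, 0 °C; then K2CO3 (0.5 equiv), degassed MeOH, rt, argon; aq. NH4Cl/Na2S2O4 work-up
Reagents that add atoms: trichloroacetyl isocyanate, O=C=NC(=O)C(Cl)(Cl)Cl
Why: Acyl-isocyanate carbamoylation of the only free hydroxyl followed by one base-catalysed methanolysis removes the trichloroacetyl group, both benzoates and both aryl silyl ethers while the primary carbamate, lactam and methyl ethers survive, and the reducing work-up keeps the hydroquinone.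

## Compound list

1 | 3-bromo-2-hydroxy-5-methoxybenzaldehyde | O=Cc1cc(OC)cc(Br)c1O | starting material
2 | 3-bromo-2,5-bis[(dibromoboranyl)oxy]benzaldehyde | O=Cc1cc(OB(Br)Br)cc(Br)c1OB(Br)Br | intermediate
3 | 3-bromo-2,5-dihydroxybenzaldehyde | O=Cc1cc(O)cc(Br)c1O | intermediate
4 | 3-bromo-2,5-bis(tert-butyldimethylsilyloxy)benzaldehyde | O=Cc1cc(O[Si](C)(C)C(C)(C)C)cc(Br)c1O[Si](C)(C)C(C)(C)C | intermediate
5 | (Z)-crotylboronic acid pinacol ester | C/C=C\CB1OC(C)(C)C(C)(C)O1 | starting material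
6 | pinacol borate ester of 7 (O-B at C-15) | Brc1cc(O[Si](C)(C)C(C)(C)C)cc(c1O[Si](C)(C)C(C)(C)C)[C@H](OB2OC(C)(C)C(C)(C)O2)[C@@H](C)C=C | intermediate
7 | (1R,2S)-1-[3-bromo-2,5-bis(tert-butyldimethylsilyloxy)phenyl]-2-methylbut-3-en-1-ol | Brc1cc(O[Si](C)(C)C(C)(C)C)cc(c1O[Si](C)(C)C(C)(C)C)[C@H](O)[C@@H](C)C=C | intermediate
8 | 1-bromo-2,5-bis(tert-butyldimethylsilyloxy)-3-[(1R,2S)-1-methoxy-2-methylbut-3-en-1-yl]benzene | Brc1cc(O[Si](C)(C)C(C)(C)C)cc(c1O[Si](C)(C)C(C)(C)C)[C@H](OC)[C@@H](C)C=C | intermediate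
9 | (4S,5R)-5-[3-bromo-2,5-bis(tert-butyldimethylsilyloxy)phenyl]-5-methoxy-4-methylpentanal | Brc1cc(O[Si](C)(C)C(C)(C)C)cc(c1O[Si](C)(C)C(C)(C)C)[C@H](OC)[C@@H](C)CCC=O | intermediate
10 | (2S,4S,5R)-5-[3-bromo-2,5-bis(tert-butyldimethylsilyloxy)phenyl]-5-methoxy-4-methyl-1-oxopentan-2-yl benzoate | Brc1cc(O[Si](C)(C)C(C)(C)C)cc(c1O[Si](C)(C)C(C)(C)C)[C@H](OC)[C@@H](C)C[C@H](OC(=O)c2ccccc2)C=O | intermediate
11 | pinacol borate ester of 12 (O-B at C-11) | Brc1cc(O[Si](C)(C)C(C)(C)C)cc(c1O[Si](C)(C)C(C)(C)C)[C@H](OC)[C@@H](C)C[C@H](OC(=O)c2ccccc2)[C@H](OB3OC(C)(C)C(C)(C)O3)[C@@H](C)C=C | intermediate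
12 | (3S,4R,5S,7S,8R)-8-[3-bromo-2,5-bis(tert-butyldimethylsilyloxy)phenyl]-4-hydroxy-8-methoxy-3,7-dimethyloct-1-en-5-yl benzoate | Brc1cc(O[Si](C)(C)C(C)(C)C)cc(c1O[Si](C)(C)C(C)(C)C)[C@H](OC)[C@@H](C)C[C@H](OC(=O)c2ccccc2)[C@H](O)[C@@H](C)C=C | intermediate
13 | (3S,4R,5S,7S,8R)-8-[3-bromo-2,5-bis(tert-butyldimethylsilyloxy)phenyl]-8-methoxy-3,7-dimethyloct-1-ene-4,5-diyl dibenzoate | Brc1cc(O[Si](C)(C)C(C)(C)C)cc(c1O[Si](C)(C)C(C)(C)C)[C@H](OC)[C@@H](C)C[C@H](OC(=O)c2ccccc2)[C@H](OC(=O)c3ccccc3)[C@@H](C)C=C | intermediate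
14 | methacrolein (2-methylprop-2-enal) | C=C(C)C=O | starting material
15 | (2E,4S,5R,6S,8S,9R)-9-[3-bromo-2,5-bis(tert-butyldimethylsilyloxy)phenyl]-9-methoxy-2,4,8-trimethyl-1-oxonon-2-ene-5,6-diyl dibenzoate | Brc1cc(O[Si](C)(C)C(C)(C)C)cc(c1O[Si](C)(C)C(C)(C)C)[C@H](OC)[C@@H](C)C[C@H](OC(=O)c2ccccc2)[C@H](OC(=O)c3ccccc3)[C@@H](C)/C=C(\C)C=O | intermediate
16 | allyl methyl ether (3-methoxyprop-1-ene) | C=CCOC | starting material
17 | (Z)-3-methoxyallyllithium | [Li]C/C=C\OC | intermediate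
18 | lithium isopropoxy[(2Z)-3-methoxyprop-2-en-1-yl](pinacolato)borate | [Li+].CO/C=C\C[B-]1(OC(C)C)OC(C)(C)C(C)(C)O1 | intermediate
19 | 2-[(2Z)-3-methoxyprop-2-en-1-yl]-4,4,5,5-tetramethyl-1,3,2-dioxaborolane | CO/C=C\CB1OC(C)(C)C(C)(C)O1 | intermediate
20 | pinacol borate ester of 21 (O-B at C-7) | Brc1cc(O[Si](C)(C)C(C)(C)C)cc(c1O[Si](C)(C)C(C)(C)C)[C@H](OC)[C@@H](C)C[C@H](OC(=O)c2ccccc2)[C@H](OC(=O)c3ccccc3)[C@@H](C)/C=C(\C)[C@H](OB4OC(C)(C)C(C)(C)O4)[C@@H](OC)C=C | intermediate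
21 | (3S,4S,5E,7S,8R,9S,11S,12R)-12-[3-bromo-2,5-bis(tert-butyldimethylsilyloxy)phenyl]-4-hydroxy-3,12-dimethoxy-5,7,11-trimethyldodeca-1,5-diene-8,9-diyl dibenzoate | Brc1cc(O[Si](C)(C)C(C)(C)C)cc(c1O[Si](C)(C)C(C)(C)C)[C@H](OC)[C@@H](C)C[C@H](OC(=O)c2ccccc2)[C@H](OC(=O)c3ccccc3)[C@@H](C)/C=C(\C)[C@H](O)[C@@H](OC)C=C | intermediate
22 | acrolein | C=CC=O | starting material
23 | ethyl 2-(triphenylphosphoranylidene)propanoate | CCOC(=O)C(C)=P(c1ccccc1)(c1ccccc1)c1ccccc1 | starting material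
24 | ethyl (2E)-2-methylpenta-2,4-dienoate | C=C/C=C(\C)C(=O)OCC | intermediate
25 | (2E)-2-methylpenta-2,4-dienamide | C=C/C=C(\C)C(N)=O | intermediate
26 | (2E,4Z,6S,7S,8E,10S,11R,12S,14S,15R)-11,12-bis(benzoyloxy)-15-[3-bromo-2,5-bis(tert-butyldimethylsilyloxy)phenyl]-7-hydroxy-6,15-dimethoxy-2,8,10,14-tetramethylpentadeca-2,4,8-trienamide | Brc1cc(O[Si](C)(C)C(C)(C)C)cc(c1O[Si](C)(C)C(C)(C)C)[C@H](OC)[C@@H](C)C[C@H](OC(=O)c2ccccc2)[C@H](OC(=O)c3ccccc3)[C@@H](C)/C=C(\C)[C@H](O)[C@@H](OC)/C=C\C=C(/C)C(N)=O | intermediate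
27 | 19-membered macrolactam: N-aryl amide of the C-1 to C-15 chain (6S,7S,10S,11R,12S,14S,15R; 2E,4Z,8E) with free 7-OH, 11,12-dibenzoate, 6- and 15-OMe and both phenols as tert-butyldimethylsilyl ethers | CO[C@H]1/C=C\C=C(/C)C(=O)Nc2cc(O[Si](C)(C)C(C)(C)C)cc(c2O[Si](C)(C)C(C)(C)C)[C@H](OC)[C@@H](C)C[C@H](OC(=O)c3ccccc3)[C@H](OC(=O)c4ccccc4)[C@@H](C)/C=C(\C)[C@@H]1O | intermediate
28 | N-trichloroacetyl carbamate of 27 at the C-7 oxygen | CO[C@H]1/C=C\C=C(/C)C(=O)Nc2cc(O[Si](C)(C)C(C)(C)C)cc(c2O[Si](C)(C)C(C)(C)C)[C@H](OC)[C@@H](C)C[C@H](OC(=O)c3ccccc3)[C@H](OC(=O)c4ccccc4)[C@@H](C)/C=C(\C)[C@@H]1OC(=O)NC(=O)C(Cl)(Cl)Cl | intermediate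
29 | CNP0523404.1: hydroquinone ansamycin lactam (6S,7S,10S,11R,12S,14S,15R; 2E,4Z,8E) with 7-carbamate, 11,12-diol and 6,15-dimethoxy groups | CO[C@H]1/C=C\C=C(/C)C(=O)Nc2cc(O)cc(c2O)[C@H](OC)[C@@H](C)C[C@H](O)[C@H](O)[C@@H](C)/C=C(\C)[C@@H]1OC(N)=O | target

## Step count and risks

Total step count: 16. Longest linear sequence: 13 steps (steps 1–9, 11, 14, 15, 16); steps 10, 12 and 13 make reagents 19 and 25.

Three steps most likely to fail:

**Step 14 (proposed new Z-selective cross-metathesis).** Risks are low turnover with the hindered allylic ether, homocoupling of 25 and erosion of Z-selectivity. The fallback uses known chemistry, sets out from 21 and comes back at 26. Compound 21 is silylated (TESOTf, 2,6-lutidine, CH2Cl2, −78 °C) to the C-7 triethylsilyl ether F1. OsO4 (2 mol%)/NaIO4/2,6-lutidine in dioxane–water cleaves only the monosubstituted vinyl group to the α-methoxy aldehyde F2. Stork–Zhao olefination ((iodomethyl)triphenylphosphonium iodide, NaN(SiMe3)2, THF/DMPU, −78 °C) gives the (Z)-vinyl iodide F3. Pd(PPh3)4-catalysed formylation (CO 1 atm, Bu3SnH by syringe pump, THF, 50 °C) gives the (Z)-enal F4. In parallel, commercial (carbamoylmethyl)triphenylphosphonium chloride is deprotonated (aq. NaOH) to (carbamoylmethylene)triphenylphosphorane F5, C-methylated with MeI to (1-carbamoylethyl)triphenylphosphonium iodide F6 and deprotonated again to 2-(triphenylphosphoranylidene)propanamide F7. Wittig reaction of F4 with F7 (toluene, 60 °C) gives the TES-protected (2E,4Z)-dienamide F8. PPTS in MeOH at 0 °C removes the triethylsilyl group and delivers 26.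

**Step 15 (copper-catalysed macro-N-arylation).** Risks are the ortho silyloxy group slowing the coupling and loss of aryl silyl ethers at 100 °C. The fallback changes the ring-closing bond, sets out from 21 and comes back at 27. Compound 21 is N-arylated intermolecularly with 25 (CuI 10 mol%, N,N'-dimethylethylenediamine, K2CO3, BHT, toluene, 90 °C) to the N-aryl dienamide F9. The ring is then closed at C-4=C-5 by ring-closing metathesis at 2 mM with the cyclometalated catalyst Ru(κ2-NO3)(κ2-C,C-L)(=CH-C6H4-2-OiPr) used in step 14, giving 27. This fallback relies on the same untested diene reactivity as step 14, now intramolecular.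

**Step 9 (methacrolein cross-metathesis on an α-branched alkene).** The risk is slow or incomplete conversion. The fallback is a two-step cleavage and olefination by known chemistry, sets out from 13 and comes back at 15. Ozonolysis of 13 (O3, CH2Cl2, −78 °C; PPh3) gives the β-benzoyloxy aldehyde F10. Wittig reaction with commercial 2-(triphenylphosphoranylidene)propanal (benzene, 70 °C, no added base, to limit benzoate elimination) gives 15.

Further compounds
F1 | step 14 | C-7 triethylsilyl ether of 21 | Brc1cc(O[Si](C)(C)C(C)(C)C)cc(c1O[Si](C)(C)C(C)(C)C)[C@H](OC)[C@@H](C)C[C@H](OC(=O)c2ccccc2)[C@H](OC(=O)c3ccccc3)[C@@H](C)/C=C(\C)[C@H](O[Si](CC)(CC)CC)[C@@H](OC)C=C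
F2 | step 14 | C-5 aldehyde (α-methoxy aldehyde) from cleavage of the vinyl group of F1 | Brc1cc(O[Si](C)(C)C(C)(C)C)cc(c1O[Si](C)(C)C(C)(C)C)[C@H](OC)[C@@H](C)C[C@H](OC(=O)c2ccccc2)[C@H](OC(=O)c3ccccc3)[C@@H](C)/C=C(\C)[C@H](O[Si](CC)(CC)CC)[C@@H](OC)C=O
F3 | step 14 | (Z)-vinyl iodide at C-4=C-5 | Brc1cc(O[Si](C)(C)C(C)(C)C)cc(c1O[Si](C)(C)C(C)(C)C)[C@H](OC)[C@@H](C)C[C@H](OC(=O)c2ccccc2)[C@H](OC(=O)c3ccccc3)[C@@H](C)/C=C(\C)[C@H](O[Si](CC)(CC)CC)[C@@H](OC)/C=C\I
F4 | step 14 | (Z)-enal with C-3 as aldehyde | Brc1cc(O[Si](C)(C)C(C)(C)C)cc(c1O[Si](C)(C)C(C)(C)C)[C@H](OC)[C@@H](C)C[C@H](OC(=O)c2ccccc2)[C@H](OC(=O)c3ccccc3)[C@@H](C)/C=C(\C)[C@H](O[Si](CC)(CC)CC)[C@@H](OC)/C=C\C=O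
F5 | step 14 | (carbamoylmethylene)triphenylphosphorane | NC(=O)C=P(c1ccccc1)(c1ccccc1)c1ccccc1
F6 | step 14 | (1-carbamoylethyl)triphenylphosphonium iodide | CC(C(N)=O)[P+](c1ccccc1)(c1ccccc1)c1ccccc1.[I-]
F7 | step 14 | 2-(triphenylphosphoranylidene)propanamide | CC(C(N)=O)=P(c1ccccc1)(c1ccccc1)c1ccccc1
F8 | step 14 | C-7 triethylsilyl ether of 26 | Brc1cc(O[Si](C)(C)C(C)(C)C)cc(c1O[Si](C)(C)C(C)(C)C)[C@H](OC)[C@@H](C)C[C@H](OC(=O)c2ccccc2)[C@H](OC(=O)c3ccccc3)[C@@H](C)/C=C(\C)[C@H](O[Si](CC)(CC)CC)[C@@H](OC)/C=C\C=C(/C)C(N)=O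
F9 | step 15 | N-aryl (2E)-2-methylpenta-2,4-dienamide of the C-5 to C-15 chain with terminal vinyl and free 7-OH | C=C/C=C(\C)C(=O)Nc1cc(O[Si](C)(C)C(C)(C)C)cc(c1O[Si](C)(C)C(C)(C)C)[C@H](OC)[C@@H](C)C[C@H](OC(=O)c2ccccc2)[C@H](OC(=O)c3ccccc3)[C@@H](C)/C=C(\C)[C@H](O)[C@@H](OC)C=C
F10 | step 9 | C-9 aldehyde from ozonolysis of 13 | Brc1cc(O[Si](C)(C)C(C)(C)C)cc(c1O[Si](C)(C)C(C)(C)C)[C@H](OC)[C@@H](C)C[C@H](OC(=O)c2ccccc2)[C@H](OC(=O)c3ccccc3)[C@@H](C)C=O
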